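**Retrosynthetic overview**

1. Atom labels used throughout: ring carbons C1 (C(OH) carrying the acyl chain), C5 (ester carbon), C6 (lactone O–CH), C7, C8 (CH2), C9 (CHOH), C10 (CHMe); side chain C2(=O)–C3–C4(OH); lactone C11(=C13H2)–C12(=O).
2. Last disconnection: the cis-fused α-methylene-γ-lactone and the C9 hydroxyl come from an 8-oxabicyclo[3.2.1]octane whose oxygen bridges C6 and C9; an endo acrylate on C7 opens the bridge at C6 with inversion.
3. On the bicycle: the C5 ester comes from a C1–OH-directed reduction of a C5 ketone plus acylation; C1–C2 comes from a 2-lithio-1,3-dithiane (built from (R)-propylene oxide) adding to the C1 ketone on its open face; the α-methylene comes from Eschenmoser methylenation.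
4. Key disconnection: the seven-membered carbocycle (bonds C5–C6 and C9–C10) by [4+3] cycloaddition of a chiral 1-alkoxy-2-silyloxyallyl cation (an α-keto cation, i.e. an enolonium equivalent) with tert-butyl 3-furylacetate; C7 is then set by exo hydrogenation.
5. Ring order: oxygen-bridged seven-membered ring first (step 5), γ-lactone last (step 14).

Assumption: the (R)-1-phenylethyl auxiliary is taken to expose the cation face that leads to the bicycle enantiomer drawn; if the sense proves opposite, (S)-1-phenylethanol is used in step 3 and nothing else changes.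

**Route**

Step 1
Reactants: 1 3-bromofuran; 2 (2-tert-butoxy-2-oxoethyl)zinc bromide (BrZnCH2CO2t-Bu)
Product: 3 tert-butyl 2-(furan-3-yl)acetate
Conditions: bis(dibenzylideneacetone)palladium (2 mol %), P(t-Bu)3 (2 mol %), THF, rt
Reagents that add atoms: none
Why: Palladium-catalysed coupling of a Reformatsky zinc enolate with a heteroaryl bromide (Hartwig-type α-arylation, mechanistically a Negishi coupling) runs at room temperature and leaves the furan and the tert-butyl ester untouched; no stereocentre is formed.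

Step 2
Reactants: 4 1,1-dimethoxypropan-2-one
Product: 6 1,1-dimethoxybutan-2-one, via lithium enolate 5 (not isolated)
Conditions: LiN(i-Pr)2 (1.05 equiv), THF, −78 °C; MeI, −78 → −20 °C
Reagents that add atoms: iodomethane, CI
Why: Kinetic deprotonation occurs at the methyl group only and the lithium enolate is C-methylated (enolate alkylation); no stereocentre is formed.

Step 3
Reactants: 6 1,1-dimethoxybutan-2-one; 7 (R)-1-phenylethanol
Product: 8 1-methoxy-1-[(1R)-1-phenylethoxy]butan-2-one (about 1:1 at the acetal carbon)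
Conditions: PPTS (5 mol %), cyclohexane, 70 °C, 5 Å molecular sieves
Reagents that add atoms: none
Why: Acid-catalysed transacetalisation (Hoffmann-type mixed acetal) exchanges one methoxy group when methanol is removed; the carbinol centre of 7 is untouched and the acetal centre does not matter because it becomes planar in step 5.

Step 4
Reactants: 8 1-methoxy-1-[(1R)-1-phenylethoxy]butan-2-one
Product: 10 triethyl{[(2Z)-1-methoxy-1-[(1R)-1-phenylethoxy]but-2-en-2-yl]oxy}silane, via lithium enolate 9 (not isolated)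
Conditions: LiN(i-Pr)2, THF, −78 °C; Et3SiCl, −78 → 0 °C
Reagents that add atoms: chlorotriethylsilane, CC[Si](Cl)(CC)CC
Why: Kinetic enolisation towards the ethyl group and O-silylation (silyl enol ether formation) give mainly the Z enol ether, whose geometry is not decisive because the methyl-bearing carbon is epimerisable in the cycloadduct.

Step 5
Reactants: 3 tert-butyl 2-(furan-3-yl)acetate; 10 triethyl{[(2Z)-1-methoxy-1-[(1R)-1-phenylethoxy]but-2-en-2-yl]oxy}silane
Product: 12 tert-butyl 2-[(1R,2S,4R,5S)-2-methyl-3-oxo-4-[(1R)-1-phenylethoxy]-8-oxabicyclo[3.2.1]oct-6-en-6-yl]acetate, via oxyallyl cation triflate 11 (not isolated)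
Conditions: Et3SiOTf (10 mol %), 3 (1.2 equiv), CH2Cl2, −95 → −78 °C; then Et3N, MeOH, rt
Reagents that add atoms: none
Why: Hoffmann–Albizati [4+3] cycloaddition, in which the silyl triflate ionises the mixed acetal to the 1-alkoxy-2-silyloxyallyl cation 11, an α-keto cation (enolonium equivalent) whose oxocarbenium carbon (future C5) bonds first to the more nucleophilic furan C2 next to the CH2CO2t-Bu arm while its enol ether terminus (future C10) closes onto furan C5, so that two normally nucleophilic ketone α-carbons are joined to the two nucleophilic furan α-carbons and the seven-membered ring, the C6–O–C9 bridge and the regiochemistry arise at once; the (R)-1-phenylethoxy group shields one face of the cation and thereby fixes C6 and C9, and mild base equilibration leaves the C5 alkoxy and C10 methyl groups both equatorial.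

Step 6
Reactants: 12 tert-butyl 2-[(1R,2S,4R,5S)-2-methyl-3-oxo-4-[(1R)-1-phenylethoxy]-8-oxabicyclo[3.2.1]oct-6-en-6-yl]acetate
Product: 13 tert-butyl 2-[(1R,2S,4R,5S,6S)-4-hydroxy-2-methyl-3-oxo-8-oxabicyclo[3.2.1]octan-6-yl]acetate
Conditions: H2 (1 atm), Pd(OH)2/C, EtOAc/EtOH, rt
Reagents that add atoms: none
Why: Heterogeneous hydrogenation delivers H2 to the strained bridge alkene from the exo face (the side of the oxygen bridge), which places the CH2CO2t-Bu arm endo and sets C7, and the same catalyst hydrogenolyses the benzylic auxiliary ether to the equatorial C5 alcohol with retention.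

Step 7
Reactants: 14 1,3-dithiane; 15 (R)-2-methyloxirane
Product: 18 tert-butyl{[(2R)-1-(1,3-dithian-2-yl)propan-2-yl]oxy}dimethylsilane, via 2-lithio-1,3-dithiane 16 (not isolated), via lithium alkoxide 17 (not isolated)
Conditions: n-BuLi, THF, −30 °C; 15, −30 → 0 °C; then t-BuMe2SiCl, DMPU, 0 °C → rt
Reagents that add atoms: tert-butyl(chloro)dimethylsilane, CC(C)(C)[Si](C)(C)Cl
Why: Corey–Seebach lithiation and SN2 opening of the epoxide at its CH2 terminus leave the (R) carbinol centre (C4 of the target) untouched, and the lithium alkoxide is silylated in the same flask.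

Step 8
Reactants: 13 tert-butyl 2-[(1R,2S,4R,5S,6S)-4-hydroxy-2-methyl-3-oxo-8-oxabicyclo[3.2.1]octan-6-yl]acetate; 18 tert-butyl{[(2R)-1-(1,3-dithian-2-yl)propan-2-yl]oxy}dimethylsilane
Product: 20 tert-butyl 2-[(1R,2S,3S,4R,5S,6S)-3-{2-[(2R)-2-(tert-butyldimethylsilyloxy)propyl]-1,3-dithian-2-yl}-3,4-dihydroxy-2-methyl-8-oxabicyclo[3.2.1]octan-6-yl]acetate, via 2-lithiated dithiane 19 (not isolated)
Conditions: 18 (2.5 equiv), n-BuLi (2.5 equiv), THF, −25 °C, 3 h; then 13, −78 → −40 °C; H2O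
Reagents that add atoms: none
Why: Corey–Seebach acyl anion addition to a ketone, in which the first equivalent of 19 forms the C5 lithium alkoxide and the 8-oxabicyclo[3.2.1]octan-3-one can only be attacked equatorially from the face remote from the C7–C8 bridge, so the masked acyl group ends up cis to the oxygen bridge and the new C1 hydroxyl axial, which is the target C1 configuration.

Step 9
Reactants: 20 tert-butyl 2-[(1R,2S,3S,4R,5S,6S)-3-{2-[(2R)-2-(tert-butyldimethylsilyloxy)propyl]-1,3-dithian-2-yl}-3,4-dihydroxy-2-methyl-8-oxabicyclo[3.2.1]octan-6-yl]acetate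
Product: 23 tert-butyl 2-[(1R,2S,3S,4R,5S,6S)-3-{2-[(2R)-2-(tert-butyldimethylsilyloxy)propyl]-1,3-dithian-2-yl}-3,4-dihydroxy-2-methyl-8-oxabicyclo[3.2.1]octan-6-yl]prop-2-enoate, via Mannich base 21 (not isolated), via methiodide 22 (not isolated)
Conditions: LiN(i-Pr)2 (3.3 equiv), THF, −78 °C; CH2=NMe2+ I−, −78 → 0 °C; H2O; then MeI, CH2Cl2/MeOH, rt; aq. NaHCO3
Reagents that add atoms: N,N-dimethylmethyleneiminium iodide (Eschenmoser's salt), C=[N+](C)C.[I-]
Why: Eschenmoser α-methylenation, in which the ester enolate undergoes a Mannich reaction and quaternisation followed by E1cB loss of Me3N gives the acrylate at a stage where no ketone and no epimerisable acyl group is present; the C11 centre created in 21 is destroyed again.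

Step 10
Reactants: 23 tert-butyl 2-[(1R,2S,3S,4R,5S,6S)-3-{2-[(2R)-2-(tert-butyldimethylsilyloxy)propyl]-1,3-dithian-2-yl}-3,4-dihydroxy-2-methyl-8-oxabicyclo[3.2.1]octan-6-yl]prop-2-enoate
Product: 24 tert-butyl 2-[(1R,2S,3S,5S,6S)-3-{2-[(2R)-2-(tert-butyldimethylsilyloxy)propyl]-1,3-dithian-2-yl}-3-hydroxy-2-methyl-4-oxo-8-oxabicyclo[3.2.1]octan-6-yl]prop-2-enoate
Conditions: (COCl)2, DMSO, CH2Cl2, −78 °C; Et3N, −78 → −20 °C
Reagents that add atoms: none
Why: Swern oxidation converts the only secondary alcohol into the C5 ketone and is compatible with the dithiane, the tertiary alcohol and the acrylate; C5 becomes planar so that its configuration can be reset.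

Step 11
Reactants: 24 tert-butyl 2-[(1R,2S,3S,5S,6S)-3-{2-[(2R)-2-(tert-butyldimethylsilyloxy)propyl]-1,3-dithian-2-yl}-3-hydroxy-2-methyl-4-oxo-8-oxabicyclo[3.2.1]octan-6-yl]prop-2-enoate
Product: 25 tert-butyl 2-[(1R,2S,3S,4S,5S,6S)-3-{2-[(2R)-2-(tert-butyldimethylsilyloxy)propyl]-1,3-dithian-2-yl}-3,4-dihydroxy-2-methyl-8-oxabicyclo[3.2.1]octan-6-yl]prop-2-enoate
Conditions: Me4N[BH(OAc)3], MeCN/AcOH (1:1), −20 °C
Reagents that add atoms: none
Why: Saksena–Evans hydroxyl-directed reduction, in which the axial C1–OH binds the triacetoxyborohydride and delivers hydride to its own face of the adjacent C5 carbonyl, giving the trans-diol with the axial C5–OH cis to the oxygen bridge as required in the target.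

Step 12
Reactants: 25 tert-butyl 2-[(1R,2S,3S,4S,5S,6S)-3-{2-[(2R)-2-(tert-butyldimethylsilyloxy)propyl]-1,3-dithian-2-yl}-3,4-dihydroxy-2-methyl-8-oxabicyclo[3.2.1]octan-6-yl]prop-2-enoate; 26 (R)-2-methylbutanoic acid
Product: 28 tert-butyl 2-[(1R,2S,3S,4S,5S,6S)-3-{2-[(2R)-2-(tert-butyldimethylsilyloxy)propyl]-1,3-dithian-2-yl}-3-hydroxy-2-methyl-4-{[(2R)-2-methylbutanoyl]oxy}-8-oxabicyclo[3.2.1]octan-6-yl]prop-2-enoate, via mixed anhydride 27 (not isolated)
Conditions: 26, 2,4,6-Cl3C6H2COCl, Et3N, THF, rt; then 25, DMAP, toluene, 40 °C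
Reagents that add atoms: none
Why: Yamaguchi esterification acylates the only secondary hydroxyl (the tertiary C1–OH is inert) and carries the (R) centre of the acid over unchanged, as in the established installation of 2-methylbutanoates on hindered secondary alcohols.

Step 13
Reactants: 28 tert-butyl 2-[(1R,2S,3S,4S,5S,6S)-3-{2-[(2R)-2-(tert-butyldimethylsilyloxy)propyl]-1,3-dithian-2-yl}-3-hydroxy-2-methyl-4-{[(2R)-2-methylbutanoyl]oxy}-8-oxabicyclo[3.2.1]octan-6-yl]prop-2-enoate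
Product: 29 tert-butyl 2-[(1R,2S,3S,4S,5S,6S)-3-[(3R)-3-(tert-butyldimethylsilyloxy)butanoyl]-3-hydroxy-2-methyl-4-{[(2R)-2-methylbutanoyl]oxy}-8-oxabicyclo[3.2.1]octan-6-yl]prop-2-enoate
Conditions: PhI(OCOCF3)2, MeCN/H2O (9:1), 0 °C, 10 min
Reagents that add atoms: water, O
Why: Stork–Zhao oxidative hydrolysis of the 1,3-dithiane is fast at 0 °C and unmasks the C2 ketone, completing the acyl anion sequence without touching the acrylate, the esters or the silyl ether; no stereocentre is affected.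

Step 14
Reactants: 29 tert-butyl 2-[(1R,2S,3S,4S,5S,6S)-3-[(3R)-3-(tert-butyldimethylsilyloxy)butanoyl]-3-hydroxy-2-methyl-4-{[(2R)-2-methylbutanoyl]oxy}-8-oxabicyclo[3.2.1]octan-6-yl]prop-2-enoate
Product: 31 (3aS,5R,6S,7S,8S,8aR)-5,7-dihydroxy-7-[(3R)-3-hydroxybutanoyl]-6-methyl-3-methylidene-2-oxooctahydro-2H-cyclohepta[b]furan-8-yl (2R)-2-methylbutanoate (target), via silylated lactone 30 (not isolated)
Conditions: Me3SiOTf (3 equiv), CH2Cl2, −40 → 0 °C; then 1 M aq. HCl, THF, rt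
Reagents that add atoms: none
Why: Proposed new method: Me3SiOTf turns the tert-butyl ester into a silyl ester and silylates the bridging ether oxygen, and the ester carbonyl oxygen, held on the endo face directly behind the C6–O bond, opens the silyloxonium ion by intramolecular SN2 with inversion at C6 to give the cis-fused α-methylene-γ-lactone while C9 keeps the bridge oxygen as its hydroxyl, after which aqueous acid removes all silyl groups; the closest known reactions are acid-promoted SN2 openings of 7-oxanorbornanes and related oxygen-bridged bicycles with inversion, neighbouring-carboxyl openings of epoxides and oxetanes to lactones, and silyl triflate cleavage of tert-butyl esters.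

**Compound list**

1 | 3-bromofuran | Brc1ccoc1 | starting material
2 | (2-tert-butoxy-2-oxoethyl)zinc bromide | CC(C)(C)OC(=O)C[Zn]Br | starting material
3 | tert-butyl 2-(furan-3-yl)acetate | CC(C)(C)OC(=O)Cc1ccoc1 | intermediate
4 | 1,1-dimethoxypropan-2-one | COC(OC)C(C)=O | starting material
5 | lithium 3,3-dimethoxyprop-1-en-2-olate | [Li]OC(=C)C(OC)OC | intermediate (not isolated)
6 | 1,1-dimethoxybutan-2-one | CCC(=O)C(OC)OC | intermediate
7 | (R)-1-phenylethanol | C[C@@H](O)c1ccccc1 | starting material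
8 | 1-methoxy-1-[(1R)-1-phenylethoxy]butan-2-one (acetal epimers) | CCC(=O)C(OC)O[C@H](C)c1ccccc1 | intermediate
9 | lithium (2Z)-1-methoxy-1-[(1R)-1-phenylethoxy]but-2-en-2-olate | C/C=C(\O[Li])C(OC)O[C@H](C)c1ccccc1 | intermediate (not isolated)
10 | triethyl{[(2Z)-1-methoxy-1-[(1R)-1-phenylethoxy]but-2-en-2-yl]oxy}silane | C/C=C(\O[Si](CC)(CC)CC)C(OC)O[C@H](C)c1ccccc1 | intermediate
11 | 1-[(1R)-1-phenylethoxy]-2-(triethylsilyloxy)but-2-en-1-ylium trifluoromethanesulfonate (oxyallyl cation, oxocarbenium form) | C/C=C(\O[Si](CC)(CC)CC)C=[O+][C@H](C)c1ccccc1.[O-]S(=O)(=O)C(F)(F)F | intermediate (not isolated)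
12 | tert-butyl 2-[(1R,2S,4R,5S)-2-methyl-3-oxo-4-[(1R)-1-phenylethoxy]-8-oxabicyclo[3.2.1]oct-6-en-6-yl]acetate | [C@@H]12C(CC(=O)OC(C)(C)C)=C[C@@H](O1)[C@H](C)C(=O)[C@@H]2O[C@H](C)c1ccccc1 | intermediate
13 | tert-butyl 2-[(1R,2S,4R,5S,6S)-4-hydroxy-2-methyl-3-oxo-8-oxabicyclo[3.2.1]octan-6-yl]acetate | [C@@H]12[C@H](CC(=O)OC(C)(C)C)C[C@@H](O1)[C@H](C)C(=O)[C@@H]2O | intermediate
14 | 1,3-dithiane | C1CSCSC1 | starting material
15 | (R)-2-methyloxirane | C[C@@H]1CO1 | starting material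
16 | 2-lithio-1,3-dithiane | [Li]C1SCCCS1 | intermediate (not isolated)
17 | lithium (2R)-1-(1,3-dithian-2-yl)propan-2-olate | C[C@H](CC1SCCCS1)O[Li] | intermediate (not isolated)
18 | tert-butyl{[(2R)-1-(1,3-dithian-2-yl)propan-2-yl]oxy}dimethylsilane | C[C@H](CC1SCCCS1)O[Si](C)(C)C(C)(C)C | intermediate
19 | 2-lithio derivative of 18 | C[C@H](CC1([Li])SCCCS1)O[Si](C)(C)C(C)(C)C | intermediate (not isolated)
20 | tert-butyl 2-[(1R,2S,3S,4R,5S,6S)-3-{2-[(2R)-2-(tert-butyldimethylsilyloxy)propyl]-1,3-dithian-2-yl}-3,4-dihydroxy-2-methyl-8-oxabicyclo[3.2.1]octan-6-yl]acetate | [C@@H]12[C@H](CC(=O)OC(C)(C)C)C[C@@H](O1)[C@H](C)[C@@](O)(C3(SCCCS3)C[C@@H](C)O[Si](C)(C)C(C)(C)C)[C@@H]2O | intermediate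
21 | tert-butyl 3-(dimethylamino)-2-[bicyclic unit of 20]propanoate (C11 epimers) | [C@@H]12[C@H](C(CN(C)C)C(=O)OC(C)(C)C)C[C@@H](O1)[C@H](C)[C@@](O)(C3(SCCCS3)C[C@@H](C)O[Si](C)(C)C(C)(C)C)[C@@H]2O | intermediate (not isolated)
22 | trimethylammonium iodide of 21 | [C@@H]12[C@H](C(C[N+](C)(C)C)C(=O)OC(C)(C)C)C[C@@H](O1)[C@H](C)[C@@](O)(C3(SCCCS3)C[C@@H](C)O[Si](C)(C)C(C)(C)C)[C@@H]2O.[I-] | intermediate (not isolated)
23 | tert-butyl 2-[(1R,2S,3S,4R,5S,6S)-3-{2-[(2R)-2-(tert-butyldimethylsilyloxy)propyl]-1,3-dithian-2-yl}-3,4-dihydroxy-2-methyl-8-oxabicyclo[3.2.1]octan-6-yl]prop-2-enoate | [C@@H]12[C@H](C(=C)C(=O)OC(C)(C)C)C[C@@H](O1)[C@H](C)[C@@](O)(C3(SCCCS3)C[C@@H](C)O[Si](C)(C)C(C)(C)C)[C@@H]2O | intermediate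
24 | tert-butyl 2-[(1R,2S,3S,5S,6S)-3-{2-[(2R)-2-(tert-butyldimethylsilyloxy)propyl]-1,3-dithian-2-yl}-3-hydroxy-2-methyl-4-oxo-8-oxabicyclo[3.2.1]octan-6-yl]prop-2-enoate | [C@@H]12[C@H](C(=C)C(=O)OC(C)(C)C)C[C@@H](O1)[C@H](C)[C@@](O)(C3(SCCCS3)C[C@@H](C)O[Si](C)(C)C(C)(C)C)C2=O | intermediate
25 | tert-butyl 2-[(1R,2S,3S,4S,5S,6S)-3-{2-[(2R)-2-(tert-butyldimethylsilyloxy)propyl]-1,3-dithian-2-yl}-3,4-dihydroxy-2-methyl-8-oxabicyclo[3.2.1]octan-6-yl]prop-2-enoate | [C@@H]12[C@H](C(=C)C(=O)OC(C)(C)C)C[C@@H](O1)[C@H](C)[C@@](O)(C3(SCCCS3)C[C@@H](C)O[Si](C)(C)C(C)(C)C)[C@H]2O | intermediate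
26 | (R)-2-methylbutanoic acid | CC[C@@H](C)C(=O)O | starting material
27 | (2R)-2-methylbutanoic 2,4,6-trichlorobenzoic anhydride | CC[C@@H](C)C(=O)OC(=O)c1c(Cl)cc(Cl)cc1Cl | intermediate (not isolated)
28 | tert-butyl 2-[(1R,2S,3S,4S,5S,6S)-3-{2-[(2R)-2-(tert-butyldimethylsilyloxy)propyl]-1,3-dithian-2-yl}-3-hydroxy-2-methyl-4-{[(2R)-2-methylbutanoyl]oxy}-8-oxabicyclo[3.2.1]octan-6-yl]prop-2-enoate | [C@@H]12[C@H](C(=C)C(=O)OC(C)(C)C)C[C@@H](O1)[C@H](C)[C@@](O)(C3(SCCCS3)C[C@@H](C)O[Si](C)(C)C(C)(C)C)[C@H]2OC(=O)[C@H](C)CC | intermediate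
29 | tert-butyl 2-[(1R,2S,3S,4S,5S,6S)-3-[(3R)-3-(tert-butyldimethylsilyloxy)butanoyl]-3-hydroxy-2-methyl-4-{[(2R)-2-methylbutanoyl]oxy}-8-oxabicyclo[3.2.1]octan-6-yl]prop-2-enoate | [C@@H]12[C@H](C(=C)C(=O)OC(C)(C)C)C[C@@H](O1)[C@H](C)[C@@](O)(C(=O)C[C@@H](C)O[Si](C)(C)C(C)(C)C)[C@H]2OC(=O)[C@H](C)CC | intermediate
30 | (3aS,5R,6S,7S,8S,8aR)-7-[(3R)-3-(tert-butyldimethylsilyloxy)butanoyl]-6-methyl-3-methylidene-2-oxo-5,7-bis(trimethylsilyloxy)octahydro-2H-cyclohepta[b]furan-8-yl (2R)-2-methylbutanoate | C=C1C(=O)O[C@@H]2[C@H]1C[C@@H](O[Si](C)(C)C)[C@H](C)[C@@](O[Si](C)(C)C)(C(=O)C[C@@H](C)O[Si](C)(C)C(C)(C)C)[C@H]2OC(=O)[C@H](C)CC | intermediate (not isolated)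
31 | (3aS,5R,6S,7S,8S,8aR)-5,7-dihydroxy-7-[(3R)-3-hydroxybutanoyl]-6-methyl-3-methylidene-2-oxooctahydro-2H-cyclohepta[b]furan-8-yl (2R)-2-methylbutanoate | C=C1C(=O)O[C@@H]2[C@H]1C[C@@H](O)[C@H](C)[C@@](O)(C(=O)C[C@@H](C)O)[C@H]2OC(=O)[C@H](C)CC | target

**Step count and risks**

Total steps: 14. Longest linear sequence: 12 (steps 2–6 and 8–14, from 1,1-dimethoxypropan-2-one).

Step 5 ([4+3] cycloaddition). Risks are the wrong regioisomer, an open-chain Friedel–Crafts product, or weak facial control by the auxiliary. The fallback sets out from 1 and 10 and comes back at 12. The same silyl triflate cycloaddition is run on 3-bromofuran 1, whose bromine directs the first bond to furan C2 but is small, to give (1S,2S,4R,5R)-6-bromo-2-methyl-4-[(1R)-1-phenylethoxy]-8-oxabicyclo[3.2.1]oct-6-en-3-one F1. The acetate arm is then attached by coupling the vinyl bromide F1 with zinc reagent 2 (bis(dibenzylideneacetone)palladium, P(t-Bu)3, THF), which gives 12.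

Step 11 (hydroxyl-directed reduction). The risk is external hydride delivery, which would return the cis-diol. The fallback sets out from 13 and comes back at 25, inverting C5 while it is still α to the C1 ketone. Tf2O/pyridine converts 13 into tert-butyl 2-[(1R,2S,4R,5S,6S)-2-methyl-3-oxo-4-(trifluoromethanesulfonyloxy)-8-oxabicyclo[3.2.1]octan-6-yl]acetate F2. Bu4N+ NO2− in DMF displaces the triflate by SN2 (Lattrell–Dax inversion) and the nitrite ester hydrolyses on work-up to tert-butyl 2-[(1R,2S,4S,5S,6S)-4-hydroxy-2-methyl-3-oxo-8-oxabicyclo[3.2.1]octan-6-yl]acetate F3. Addition of 19 as in step 8, now guided by the axial lithium alkoxide, gives tert-butyl 2-[(1R,2S,3S,4S,5S,6S)-3-{2-[(2R)-2-(tert-butyldimethylsilyloxy)propyl]-1,3-dithian-2-yl}-3,4-dihydroxy-2-methyl-8-oxabicyclo[3.2.1]octan-6-yl]acetate F4. Eschenmoser methylenation as in step 9 then gives 25 without passing through 20, 23 and 24.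

Step 14 (bridge-opening lactonisation). Risks are no ether cleavage, or attack of an external nucleophile at C9. The fallback sets out from 29 and comes back at 31. TFA/H2O (9:1) first removes the tert-butyl ester and the silyl ether to give 2-[(1R,2S,3S,4S,5S,6S)-3-hydroxy-3-[(3R)-3-hydroxybutanoyl]-2-methyl-4-{[(2R)-2-methylbutanoyl]oxy}-8-oxabicyclo[3.2.1]octan-6-yl]prop-2-enoic acid F5. The bridge is then activated as an acyloxonium ion instead of a silyloxonium ion ((CF3CO)2O, cat. TfOH, CH2Cl2): the carboxyl closes the lactone at C6 and the released C9 oxygen is trapped as its trifluoroacetate, giving (3aS,5R,6S,7S,8S,8aR)-7-hydroxy-6-methyl-3-methylidene-2-oxo-5-(trifluoroacetoxy)-7-[(3R)-3-(trifluoroacetoxy)butanoyl]octahydro-2H-cyclohepta[b]furan-8-yl (2R)-2-methylbutanoate F6. NaHCO3/MeOH methanolyses the trifluoroacetates within minutes to 31.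

**Further compounds**

F1 | step 5 | (1S,2S,4R,5R)-6-bromo-2-methyl-4-[(1R)-1-phenylethoxy]-8-oxabicyclo[3.2.1]oct-6-en-3-one | [C@@H]12C(Br)=C[C@@H](O1)[C@H](C)C(=O)[C@@H]2O[C@H](C)c1ccccc1
F2 | step 11 | tert-butyl 2-[(1R,2S,4R,5S,6S)-2-methyl-3-oxo-4-(trifluoromethanesulfonyloxy)-8-oxabicyclo[3.2.1]octan-6-yl]acetate | [C@@H]12[C@H](CC(=O)OC(C)(C)C)C[C@@H](O1)[C@H](C)C(=O)[C@@H]2OS(=O)(=O)C(F)(F)F
F3 | step 11 | tert-butyl 2-[(1R,2S,4S,5S,6S)-4-hydroxy-2-methyl-3-oxo-8-oxabicyclo[3.2.1]octan-6-yl]acetate | [C@@H]12[C@H](CC(=O)OC(C)(C)C)C[C@@H](O1)[C@H](C)C(=O)[C@H]2O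
F4 | step 11 | tert-butyl 2-[(1R,2S,3S,4S,5S,6S)-3-{2-[(2R)-2-(tert-butyldimethylsilyloxy)propyl]-1,3-dithian-2-yl}-3,4-dihydroxy-2-methyl-8-oxabicyclo[3.2.1]octan-6-yl]acetate | [C@@H]12[C@H](CC(=O)OC(C)(C)C)C[C@@H](O1)[C@H](C)[C@@](O)(C3(SCCCS3)C[C@@H](C)O[Si](C)(C)C(C)(C)C)[C@H]2O
F5 | step 14 | 2-[(1R,2S,3S,4S,5S,6S)-3-hydroxy-3-[(3R)-3-hydroxybutanoyl]-2-methyl-4-{[(2R)-2-methylbutanoyl]oxy}-8-oxabicyclo[3.2.1]octan-6-yl]prop-2-enoic acid | [C@@H]12[C@H](C(=C)C(=O)O)C[C@@H](O1)[C@H](C)[C@@](O)(C(=O)C[C@@H](C)O)[C@H]2OC(=O)[C@H](C)CC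
F6 | step 14 | (3aS,5R,6S,7S,8S,8aR)-7-hydroxy-6-methyl-3-methylidene-2-oxo-5-(trifluoroacetoxy)-7-[(3R)-3-(trifluoroacetoxy)butanoyl]octahydro-2H-cyclohepta[b]furan-8-yl (2R)-2-methylbutanoate | C=C1C(=O)O[C@@H]2[C@H]1C[C@@H](OC(=O)C(F)(F)F)[C@H](C)[C@@](O)(C(=O)C[C@@H](C)OC(=O)C(F)(F)F)[C@H]2OC(=O)[C@H](C)CC
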